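**Retrosynthetic overview**

1. Oxolane last: the C2–O1 bond is closed by acid-triggered 5-exo capture of the syringyl benzylic cation by the CH2OH β to the ketone. This places the C2 aryl trans to C3.
2. Both C–aryl bonds (C2–Ar and the ketone C–Ar) come from one aryllithium adding to the aldehyde and the lactone carbonyl of a trans-3,4-disubstituted γ-butyrolactone aldehyde.
3. That lactone aldehyde comes from ozonolysis of a propenyl group and a trans-selective enolate hydroxymethylation of (S)-4-propenyl-γ-butyrolactone, which sets target C4 from C3.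
4. Key bond: target C3–C4 is made by a Johnson–Claisen [3,3] rearrangement of an (S,E)-allylic alcohol. 1,3-Chirality transfer sets target C3 and erases the purchased carbinol centre.
5. The allylic alcohol comes from (S)-but-3-yn-2-ol and formaldehyde. Ring order: γ-butyrolactone (temporary, opened when the ketone is made), then the oxolane.

Assumption: (S)-but-3-yn-2-ol is taken as an inexpensive commercial enantiopure C4 alcohol and is the only source of chirality; all other inputs are achiral catalogue chemicals.

**Route**

Step 1
Reactants: 1, (S)-but-3-yn-2-ol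
Product: 2, (4S)-pent-2-yne-1,4-diol
Conditions: n-BuLi (2.1 equiv), THF, −78 → 0 °C; (CH2O)n, 0 °C → rt
Reagents that add atoms: paraformaldehyde (formaldehyde), C=O
Why: The alkoxide/acetylide dianion adds through carbon to formaldehyde (acetylide 1,2-addition), leaving the purchased stereocentre untouched.

Step 2
Reactants: 2, (4S)-pent-2-yne-1,4-diol
Product: 3, (2E,4S)-pent-2-ene-1,4-diol
Conditions: Red-Al (3 equiv), THF, 0 °C → rt; Rochelle salt work-up
Reagents that add atoms: none
Why: Alkoxide-directed trans-hydroalumination of the propargylic alcohol gives only the E-alkene and creates or disturbs no stereocentre.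

Step 3
Reactants: 3, (2E,4S)-pent-2-ene-1,4-diol
Product: 4, (2S,3E)-5-[(tert-butyldimethylsilyl)oxy]pent-3-en-2-ol
Conditions: TBSCl (1.05 equiv), imidazole, CH2Cl2, −20 → 0 °C
Reagents that add atoms: tert-butyldimethylsilyl chloride, CC(C)(C)[Si](C)(C)Cl
Why: Kinetically selective silylation of the unhindered primary hydroxyl leaves only the secondary allylic OH free for the rearrangement.

Step 4
Reactants: 4, (2S,3E)-5-[(tert-butyldimethylsilyl)oxy]pent-3-en-2-ol
Product: 5, (4S)-4-[(1E)-prop-1-en-1-yl]oxolan-2-one
Conditions: MeC(OEt)3 (6 equiv), EtCO2H (cat.), 140 °C, −EtOH; strip volatiles; then TsOH·H2O, MeOH, rt (telescoped, ester not isolated); AgNO3–SiO2 to remove any trace (Z)-propenyl isomer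
Reagents that add atoms: triethyl orthoacetate, CC(OCC)(OCC)OCC
Why: Johnson–Claisen [3,3] rearrangement through a chair transition state with the methyl pseudo-equatorial forms the target C3–C4 bond suprafacially, transferring the (S)-carbinol chirality to the new (S) carbon centre while the original centre becomes the E-propenyl group; acid then removes TBS and the γ-hydroxy ester lactonises.

Step 5
Reactants: 5, (4S)-4-[(1E)-prop-1-en-1-yl]oxolan-2-one
Product: 6, (3S,4R)-4-[(1E)-prop-1-en-1-yl]-3-{[(triethylsilyl)oxy]methyl}oxolan-2-one (trans; the C4 descriptor changes only through CIP priorities)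
Conditions: LDA (1.1 equiv), THF, −78 °C; CH2O (g, from cracked paraformaldehyde), −78 → −40 °C; then TESCl, Et3N, DMAP (cat.), → 0 °C
Reagents that add atoms: formaldehyde, C=O; chlorotriethylsilane, CC[Si](Cl)(CC)CC
Why: The lactone enolate undergoes aldol addition to formaldehyde anti to the β-propenyl group (substrate control), setting the future target C4 trans to C3, and the alkoxide is capped in situ as the TES ether.

Step 6
Reactants: 6, (3S,4R)-4-[(1E)-prop-1-en-1-yl]-3-{[(triethylsilyl)oxy]methyl}oxolan-2-one
Product: 7, (3R,4S)-5-oxo-4-{[(triethylsilyl)oxy]methyl}oxolane-3-carbaldehyde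
Conditions: O3, CH2Cl2, −78 °C; PPh3, −78 °C → rt; used crude at once
Reagents that add atoms: ozone, [O-][O+]=O
Why: Ozonolysis with reductive work-up cleaves the propenyl C=C to the aldehyde (the old carbinol carbon leaves as acetaldehyde) under cold neutral conditions that do not enolise the α-centre.

Step 7
Reactants: 8, 4-bromo-2,6-dimethoxyphenol
Product: 9, 5-bromo-1,3-dimethoxy-2-(methoxymethoxy)benzene
Conditions: MOMCl, i-Pr2NEt, CH2Cl2, 0 °C → rt
Reagents that add atoms: chloromethyl methyl ether, COCCl
Why: O-alkylation of the phenol gives a MOM ether that tolerates Br/Li exchange and falls off in the final acid step.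

Step 8
Reactants: 7, (3R,4S)-5-oxo-4-{[(triethylsilyl)oxy]methyl}oxolane-3-carbaldehyde; 9, 5-bromo-1,3-dimethoxy-2-(methoxymethoxy)benzene (2.2 equiv)
Product: 10, (2S,3R,4RS)-1,4-bis[3,5-dimethoxy-4-(methoxymethoxy)phenyl]-4-hydroxy-3-(hydroxymethyl)-2-{[(triethylsilyl)oxy]methyl}butan-1-one (C4 carbinol epimers, partly as cyclic hemiketal)
Conditions: 9, n-BuLi (2.2 equiv), THF, −78 °C, 30 min; add 7, −78 °C, 1 h; aq NH4Cl at −78 °C
Reagents that add atoms: none beyond reactant 9, used as its aryllithium [Li]c1cc(OC)c(OCOC)c(OC)c1 (n-BuLi contributes no atoms)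
Why: Br/Li exchange gives an aryllithium that adds 1,2 to the aldehyde and once to the lactone, whose lithium lactolate is stable at −78 °C and releases the aryl ketone and the free CH2OH on work-up; the new carbinol centre is left uncontrolled because step 9 resets it.

Step 9
Reactants: 10, the keto-diol from step 8
Product: 11, [(3S,4R,5S)-5-(4-hydroxy-3,5-dimethoxyphenyl)-4-(hydroxymethyl)oxolan-3-yl](4-hydroxy-3,5-dimethoxyphenyl)methanone (target, CID53356211)
Conditions: 3 M aq HCl/THF (1:3), rt → 40 °C, monitored
Reagents that add atoms: none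
Why: Acid removes the TES and both MOM groups and ionises the p-oxygenated benzylic alcohol, and the cation is captured 5-exo by the CH2OH β to the ketone (SN1 cycloetherification); reversible ionisation places the aryl trans to the C3 CH2OH, giving the all-trans (2S,3R,4S) oxolane with C3 and C4 untouched.

**Compound list**

1 | (S)-but-3-yn-2-ol | C[C@H](O)C#C | starting material
2 | (4S)-pent-2-yne-1,4-diol | C[C@H](O)C#CCO | intermediate
3 | (2E,4S)-pent-2-ene-1,4-diol | C[C@H](O)/C=C/CO | intermediate
4 | (2S,3E)-5-[(tert-butyldimethylsilyl)oxy]pent-3-en-2-ol | C[C@H](O)/C=C/CO[Si](C)(C)C(C)(C)C | intermediate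
5 | (4S)-4-[(1E)-prop-1-en-1-yl]oxolan-2-one | O=C1C[C@@H](/C=C/C)CO1 | intermediate
6 | (3S,4R)-4-[(1E)-prop-1-en-1-yl]-3-{[(triethylsilyl)oxy]methyl}oxolan-2-one | O=C1OC[C@H](/C=C/C)[C@H]1CO[Si](CC)(CC)CC | intermediate
7 | (3R,4S)-5-oxo-4-{[(triethylsilyl)oxy]methyl}oxolane-3-carbaldehyde | O=C1OC[C@H](C=O)[C@H]1CO[Si](CC)(CC)CC | intermediate
8 | 4-bromo-2,6-dimethoxyphenol | COc1cc(Br)cc(OC)c1O | starting material
9 | 5-bromo-1,3-dimethoxy-2-(methoxymethoxy)benzene | COCOc1c(OC)cc(Br)cc1OC | intermediate
10 | (2S,3R,4RS)-1,4-bis[3,5-dimethoxy-4-(methoxymethoxy)phenyl]-4-hydroxy-3-(hydroxymethyl)-2-{[(triethylsilyl)oxy]methyl}butan-1-one | COCOc1c(OC)cc(cc1OC)C(=O)[C@H](CO[Si](CC)(CC)CC)[C@H](CO)C(O)c1cc(OC)c(OCOC)c(OC)c1 | intermediate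
11 | [(3S,4R,5S)-5-(4-hydroxy-3,5-dimethoxyphenyl)-4-(hydroxymethyl)oxolan-3-yl](4-hydroxy-3,5-dimethoxyphenyl)methanone | COc1cc(C(=O)[C@@H]2CO[C@H](c3cc(OC)c(O)c(OC)c3)[C@H]2CO)cc(OC)c1O | target

**Step count**

Total steps: 9 (step 4 is a telescoped rearrangement/lactonisation).
Longest linear sequence: 8 (steps 1–6, 8, 9 from (S)-but-3-yn-2-ol); step 7 is a one-step side branch.

**Three steps most likely to fail, with fallbacks**

- **Step 8.** Aldehyde 7 is α-chiral with a β-acyloxy group, so it can epimerise or eliminate, and the lactone can over-add.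
  - Fallback: switch to the amide series. Eschenmoser–Claisen of 4 with MeC(OMe)2NMe2, then α-hydroxymethylation and ozonolysis, gives a stable five-membered lactol in which the aldehyde is masked by the new CH2OH. ArLi then adds to the lactol and to the dimethylamide through a stable tetrahedral intermediate. The C4 epimers are equilibrated with base after ring closure.
- **Step 9.** The benzylic cation is generated with the aryl ketone present. Risks are dehydration via the γ-hydroxy-ketone lactol toward dihydrofuran or furan, slow Friedel–Crafts closure to an aryltetralone, and loss of the β-hydroxy ketone.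
  - Fallback: build the oxolane before the ketone exists. In the amide series, Lewis-acid C-arylation of the lactol (or its methyl acetal) with 2,6-dimethoxyphenol and BF3·OEt2 gives the 2-aryl-oxolane-4-carboxamide under thermodynamic trans control. The aroyl group is then installed last by ArLi addition to the amide.
- **Step 5.** Monomeric formaldehyde can polymerise, add twice, or give the α-methylene lactone, and the in situ silylation may be incomplete.
  - Fallback: deliver this carbon in the sigmatropic step. Acylate 4 with 3-(4-methoxybenzyloxy)propanoyl chloride and run an Ireland–Claisen rearrangement (LDA, TMSCl), which forms C3–C4 with the CH2O arm already attached. PMB and TBS removal with lactonisation, then DBU equilibration to the trans-lactone, rejoins the route at the stage of 6.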